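**Retrosynthetic overview**
- The target comes from hydrogenolysis of its O-benzyl ether. The dihydrofuran ring (ring B) is the only ring built and is closed last, by acid-mediated C2–O bond formation from a 1-aryl-2-(2-hydroxyaryl)propane-1,3-diol.
- That diol comes from reductive auxiliary removal from an Evans syn-aldol adduct. The key C2–C3 bond is made by a boron aldol of an (S)-4-benzyloxazolidinone arylacetyl imide with O-benzylsyringaldehyde.
- The aldol fixes C3; the trans C2 centre follows from it during ring closure.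
- The arylacetic acid comes from oxidative cleavage of an ortho-allyl group, installed by aromatic Claisen rearrangement of the allyl ether of dihydroconiferyl alcohol, itself made from eugenol.
- Both benzene rings are bought (eugenol, syringaldehyde).

Assumption: the target is made exactly as drawn, which is the 2,3-trans (2S,3R) isomer; TBS = tert-butyldimethylsilyl.

**Step 1**
Reactants: 1 eugenol (4-allyl-2-methoxyphenol)
Product: 2 dihydroconiferyl alcohol [4-(3-hydroxypropyl)-2-methoxyphenol]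
Conditions: 9-BBN (2.3 equiv), THF, 0 °C to rt; then 3 M NaOH, 30% H2O2, 0 °C to rt
Reagents that add atoms: hydrogen peroxide, OO
Why: Anti-Markovnikov hydroboration–oxidation of the terminal alkene gives the primary alcohol; the extra 9-BBN is consumed by the phenol O–H and no stereocentre is formed.

**Step 2**
Reactants: 2 dihydroconiferyl alcohol
Product: 3 3-[4-(allyloxy)-3-methoxyphenyl]propan-1-ol
Conditions: allyl bromide (1.2 equiv), K2CO3 (2 equiv), acetone, reflux
Reagents that add atoms: allyl bromide, C=CCBr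
Why: Williamson etherification in which carbonate deprotonates only the phenol, so the primary alcohol is left free.

**Step 3**
Reactants: 3 3-[4-(allyloxy)-3-methoxyphenyl]propan-1-ol
Product: 4 2-allyl-4-(3-hydroxypropyl)-6-methoxyphenol
Conditions: N,N-diethylaniline, 195 °C, sealed tube, argon
Reagents that add atoms: none
Why: Aromatic Claisen ([3,3]-sigmatropic) rearrangement delivers the allyl group to the only free ortho position, since the other ortho position carries OMe and the para position is blocked.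

**Step 4**
Reactants: 4 2-allyl-4-(3-hydroxypropyl)-6-methoxyphenol
Product: 5 tert-butyl{3-[3-allyl-4-(tert-butyldimethylsilyloxy)-5-methoxyphenyl]propoxy}dimethylsilane (bis-TBS ether)
Conditions: TBSCl (2.5 equiv), imidazole (5 equiv), DMF, rt to 40 °C
Reagents that add atoms: tert-butyldimethylsilyl chloride, CC(C)(C)[Si](C)(C)Cl
Why: Imidazole-promoted silylation protects the phenol and the primary alcohol in one operation with groups that later leave together under fluoride.

**Step 5**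
Reactants: 5 bis-TBS ether
Product: 7 2-{2-(TBS-oxy)-5-[3-(TBS-oxy)propyl]-3-methoxyphenyl}acetaldehyde, via vicinal diol 6 (not isolated)
Conditions: OsO4 (2 mol %), NaIO4 (4 equiv), 2,6-lutidine, dioxane/H2O 3:1, rt; used crude
Reagents that add atoms: osmium tetroxide, O=[Os](=O)(=O)=O; sodium periodate, [Na+].[O-]I(=O)(=O)=O
Why: Lemieux–Johnson oxidation (catalytic dihydroxylation, then periodate glycol cleavage) shortens the allyl group by one carbon without touching the electron-rich ring or the silyl ethers.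

**Step 6**
Reactants: 7 arylacetaldehyde
Product: 8 2-{2-(TBS-oxy)-5-[3-(TBS-oxy)propyl]-3-methoxyphenyl}acetic acid
Conditions: NaClO2, NaH2PO4, 2-methyl-2-butene, t-BuOH/THF/H2O, 0 °C to rt
Reagents that add atoms: sodium chlorite, [Na+].[O-]Cl=O
Why: Pinnick oxidation converts the sensitive aldehyde to the acid at about pH 4, while the alkene scavenger removes HOCl and prevents ring chlorination.

**Step 7**
Reactants: 8 arylacetic acid; 9 (S)-4-benzyloxazolidin-2-one
Product: 11 (S)-4-benzyl-3-(2-{2-(TBS-oxy)-5-[3-(TBS-oxy)propyl]-3-methoxyphenyl}acetyl)oxazolidin-2-one, via mixed pivalic anhydride 10 (not isolated)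
Conditions: PivCl, Et3N, THF, −20 °C; then 9, LiCl, −20 °C to rt
Reagents that add atoms: none
Why: N-Acylation through the mixed pivalic anhydride, where the oxazolidinone attacks the less hindered arylacetyl carbonyl under LiCl/Et3N activation, avoids strong base near the aryl silyl ether.

**Step 8**
Reactants: 12 syringaldehyde (4-hydroxy-3,5-dimethoxybenzaldehyde)
Product: 13 4-(benzyloxy)-3,5-dimethoxybenzaldehyde
Conditions: BnBr (1.2 equiv), K2CO3 (2 equiv), DMF, 60 °C
Reagents that add atoms: benzyl bromide, BrCc1ccccc1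
Why: Williamson benzylation masks the acidic phenol, which would otherwise quench the enolate, with a group that comes off by hydrogenolysis at the end.

**Step 9**
Reactants: 11 arylacetyl imide; 13 4-(benzyloxy)-3,5-dimethoxybenzaldehyde
Product: 15 (S)-4-benzyl-3-[(2S,3S)-3-(4-benzyloxy-3,5-dimethoxyphenyl)-2-{2-(TBS-oxy)-5-[3-(TBS-oxy)propyl]-3-methoxyphenyl}-3-hydroxypropanoyl]oxazolidin-2-one, via Z-boron enolate 14 (not isolated)
Conditions: Bu2BOTf (1.2 equiv), iPr2NEt (1.4 equiv), CH2Cl2, −78 to 0 °C; then 13, −78 to 0 °C; pH 7 buffer, MeOH, H2O2, 0 °C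
Reagents that add atoms: none
Why: Evans syn aldol, in which the Z-dibutylboron enolate reacts through a Zimmerman–Traxler chair on the face away from the auxiliary benzyl group, forms the key C–C bond and sets C2 (S, the future ring C3) and C3 (S) of the propanoyl chain.

**Step 10**
Reactants: 15 syn-aldol adduct
Product: 16 (1S,2R)-1-(4-benzyloxy-3,5-dimethoxyphenyl)-2-{2-(TBS-oxy)-5-[3-(TBS-oxy)propyl]-3-methoxyphenyl}propane-1,3-diol
Conditions: LiBH4 (3 equiv), THF, 0 °C to rt; aq. NH4Cl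
Reagents that add atoms: none
Why: Reductive auxiliary cleavage, with hydride attacking the exocyclic imide carbonyl, gives the primary alcohol without touching the α-aryl stereocentre (S becomes R only by CIP priority); any O-to-O silyl shift is harmless because all silyl groups leave in the next step.

**Step 11**
Reactants: 16 bis-TBS diol
Product: 17 (1S,2R)-1-(4-benzyloxy-3,5-dimethoxyphenyl)-2-[2-hydroxy-5-(3-hydroxypropyl)-3-methoxyphenyl]propane-1,3-diol
Conditions: Bu4NF (3 equiv), AcOH (3 equiv), THF, 0 °C to rt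
Reagents that add atoms: none
Why: Fluoride-driven desilylation, buffered with acetic acid, frees the ortho-phenol nucleophile and the side-chain alcohol while leaving the benzyl ether and both stereocentres untouched.

**Step 12**
Reactants: 17 triol phenol
Product: 18 3-[(2S,3R)-2-(4-benzyloxy-3,5-dimethoxyphenyl)-3-(hydroxymethyl)-7-methoxy-2,3-dihydro-1-benzofuran-5-yl]propan-1-ol
Conditions: TsOH·H2O (10 mol %), CH2Cl2/MeCN 4:1 (0.01 M), 0 °C to rt
Reagents that add atoms: none
Why: Acid-catalysed SN1 cycloetherification, in which the para-alkoxybenzylic cation is captured by the ortho-phenol, closes the five-membered ring anti to the CH2OH group on the fixed C3 centre (with equilibration through re-ionisation), giving the 2,3-trans (2S) product.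

**Step 13**
Reactants: 18 O-benzyl dihydrobenzofuran
Product: 19 3-[(2S,3R)-2-(4-hydroxy-3,5-dimethoxyphenyl)-3-(hydroxymethyl)-7-methoxy-2,3-dihydro-1-benzofuran-5-yl]propan-1-ol (target)
Conditions: H2 (1 atm), 10% Pd/C, EtOAc/MeOH, rt, stopped at one equivalent of H2
Reagents that add atoms: none
Why: Catalytic hydrogenolysis cleaves the aryl benzyl ether much faster than the cyclic benzylic C2–O bond, releasing the syringyl phenol without touching either stereocentre.

**Compound list**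
1 | eugenol (4-allyl-2-methoxyphenol) | C=CCc1ccc(O)c(OC)c1 | starting material
2 | dihydroconiferyl alcohol, 4-(3-hydroxypropyl)-2-methoxyphenol | OCCCc1ccc(O)c(OC)c1 | intermediate
3 | 3-[4-(allyloxy)-3-methoxyphenyl]propan-1-ol | C=CCOc1ccc(CCCO)cc1OC | intermediate
4 | 2-allyl-4-(3-hydroxypropyl)-6-methoxyphenol | C=CCc1cc(CCCO)cc(OC)c1O | intermediate
5 | tert-butyl{3-[3-allyl-4-(tert-butyldimethylsilyloxy)-5-methoxyphenyl]propoxy}dimethylsilane | C=CCc1cc(CCCO[Si](C)(C)C(C)(C)C)cc(OC)c1O[Si](C)(C)C(C)(C)C | intermediate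
6 | 3-{2-(TBS-oxy)-5-[3-(TBS-oxy)propyl]-3-methoxyphenyl}propane-1,2-diol (racemic at the carbinol, not isolated) | OCC(O)Cc1cc(CCCO[Si](C)(C)C(C)(C)C)cc(OC)c1O[Si](C)(C)C(C)(C)C | intermediate
7 | 2-{2-(TBS-oxy)-5-[3-(TBS-oxy)propyl]-3-methoxyphenyl}acetaldehyde | O=CCc1cc(CCCO[Si](C)(C)C(C)(C)C)cc(OC)c1O[Si](C)(C)C(C)(C)C | intermediate
8 | 2-{2-(TBS-oxy)-5-[3-(TBS-oxy)propyl]-3-methoxyphenyl}acetic acid | OC(=O)Cc1cc(CCCO[Si](C)(C)C(C)(C)C)cc(OC)c1O[Si](C)(C)C(C)(C)C | intermediate
9 | (S)-4-benzyloxazolidin-2-one | O=C1N[C@@H](Cc2ccccc2)CO1 | starting material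
10 | mixed anhydride of acid 8 with pivalic acid (not isolated) | CC(C)(C)C(=O)OC(=O)Cc1cc(CCCO[Si](C)(C)C(C)(C)C)cc(OC)c1O[Si](C)(C)C(C)(C)C | intermediate
11 | (S)-4-benzyl-3-(2-{2-(TBS-oxy)-5-[3-(TBS-oxy)propyl]-3-methoxyphenyl}acetyl)oxazolidin-2-one | O=C(Cc1cc(CCCO[Si](C)(C)C(C)(C)C)cc(OC)c1O[Si](C)(C)C(C)(C)C)N1[C@@H](Cc2ccccc2)COC1=O | intermediate
12 | syringaldehyde | COc1cc(C=O)cc(OC)c1O | starting material
13 | 4-(benzyloxy)-3,5-dimethoxybenzaldehyde | COc1cc(C=O)cc(OC)c1OCc1ccccc1 | intermediate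
14 | Z-dibutylboron enolate of imide 11 (not isolated) | CCCCB(CCCC)O/C(=C\c1cc(CCCO[Si](C)(C)C(C)(C)C)cc(OC)c1O[Si](C)(C)C(C)(C)C)N1[C@@H](Cc2ccccc2)COC1=O | intermediate
15 | (S)-4-benzyl-3-[(2S,3S)-3-(4-benzyloxy-3,5-dimethoxyphenyl)-2-{2-(TBS-oxy)-5-[3-(TBS-oxy)propyl]-3-methoxyphenyl}-3-hydroxypropanoyl]oxazolidin-2-one | O[C@H](c1cc(OC)c(OCc2ccccc2)c(OC)c1)[C@H](c1cc(CCCO[Si](C)(C)C(C)(C)C)cc(OC)c1O[Si](C)(C)C(C)(C)C)C(=O)N1[C@@H](Cc2ccccc2)COC1=O | intermediate
16 | (1S,2R)-1-(4-benzyloxy-3,5-dimethoxyphenyl)-2-{2-(TBS-oxy)-5-[3-(TBS-oxy)propyl]-3-methoxyphenyl}propane-1,3-diol | O[C@H](c1cc(OC)c(OCc2ccccc2)c(OC)c1)[C@H](c1cc(CCCO[Si](C)(C)C(C)(C)C)cc(OC)c1O[Si](C)(C)C(C)(C)C)CO | intermediate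
17 | (1S,2R)-1-(4-benzyloxy-3,5-dimethoxyphenyl)-2-[2-hydroxy-5-(3-hydroxypropyl)-3-methoxyphenyl]propane-1,3-diol | O[C@H](c1cc(OC)c(OCc2ccccc2)c(OC)c1)[C@H](c1cc(CCCO)cc(OC)c1O)CO | intermediate
18 | 3-[(2S,3R)-2-(4-benzyloxy-3,5-dimethoxyphenyl)-3-(hydroxymethyl)-7-methoxy-2,3-dihydro-1-benzofuran-5-yl]propan-1-ol | COc1cc([C@H]2Oc3c(OC)cc(CCCO)cc3[C@@H]2CO)cc(OC)c1OCc1ccccc1 | intermediate
19 | 3-[(2S,3R)-2-(4-hydroxy-3,5-dimethoxyphenyl)-3-(hydroxymethyl)-7-methoxy-2,3-dihydro-1-benzofuran-5-yl]propan-1-ol | COc1cc([C@H]2Oc3c(OC)cc(CCCO)cc3[C@@H]2CO)cc(OC)c1O | target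

**Totals**
Total step count: 13. Longest linear sequence: 12 steps (steps 1–7 and 9–13, from eugenol 1 to target 19); step 8 is a one-step side branch.

**Three steps most likely to fail, with fallbacks**

Step 9 (boron aldol). An α-aryl imide with a hindered, electron-rich aldehyde may react sluggishly, with reduced selectivity or with retro-aldol on work-up. The fallback sets out from acid 8. Couple 8 with (S)-4-benzylthiazolidine-2-thione (DCC, catalytic DMAP, CH2Cl2, 0 °C) to give (S)-4-benzyl-3-(2-{2-(TBS-oxy)-5-[3-(TBS-oxy)propyl]-3-methoxyphenyl}acetyl)thiazolidine-2-thione F1. Enolise F1 with TiCl4 (1.05 equiv), iPr2NEt (1.1 equiv) and N-methylpyrrolidinone (1.1 equiv) in CH2Cl2 at −78 to 0 °C and add aldehyde 13. The chlorotitanium enolate gives the same Evans-syn sense, affording the (2S,3S)-thiazolidinethione aldol adduct F2. The thione auxiliary is removed under very mild conditions (NaBH4, THF/EtOH, 0 °C), and the fallback comes back to the route at diol 16.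

Step 10 (LiBH4 cleavage). The free β-hydroxy imide with an acidic α-aryl proton can undergo retro-aldol or epimerise under the basic hydride conditions. The fallback sets out from adduct 15. Cap the β-hydroxyl first (TESOTf, 2,6-lutidine, CH2Cl2, −78 °C) to give the (2S,3S)-3-(triethylsilyloxy) imide F3, which cannot undergo retro-aldol. Reduce with LiBH4 in THF at 0 °C to give (2R,3S)-3-(4-benzyloxy-3,5-dimethoxyphenyl)-2-{2-(TBS-oxy)-5-[3-(TBS-oxy)propyl]-3-methoxyphenyl}-3-(triethylsilyloxy)propan-1-ol F4. The Bu4NF/AcOH conditions of step 11 then strip the triethylsilyl group with both TBS groups, and the fallback comes back to the route at triol phenol 17.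

Step 12 (acid cyclisation). The benzyl-protected cation needs a fairly strong acid, which may cause E1 elimination to a stilbene, loss of formaldehyde or oligomerisation. The fallback sets out from triol phenol 17 and reverses the order of deprotection and ring closure. Hydrogenolyse the benzyl ether first (H2, 10% Pd/C, EtOAc, rt, stopped at one equivalent) to give (1S,2R)-1-(4-hydroxy-3,5-dimethoxyphenyl)-2-[2-hydroxy-5-(3-hydroxypropyl)-3-methoxyphenyl]propane-1,3-diol F5. With the para-hydroxyl free, very weak acid suffices (pyridinium p-toluenesulfonate, THF/H2O, 40 °C). F5 loses water to the para-quinone methide 4-[(2R)-3-hydroxy-2-(2-hydroxy-5-(3-hydroxypropyl)-3-methoxyphenyl)propylidene]-2,6-dimethoxycyclohexa-2,5-dien-1-one F6, which the ortho-phenol traps by conjugate addition anti to the CH2OH group. This gives the trans ring directly, and the fallback comes back to the route at target 19.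

**Further compounds**
F1 | step 9 | (S)-4-benzyl-3-(2-{2-(TBS-oxy)-5-[3-(TBS-oxy)propyl]-3-methoxyphenyl}acetyl)thiazolidine-2-thione | O=C(Cc1cc(CCCO[Si](C)(C)C(C)(C)C)cc(OC)c1O[Si](C)(C)C(C)(C)C)N1[C@@H](Cc2ccccc2)CSC1=S
F2 | step 9 | (2S,3S)-3-(4-benzyloxy-3,5-dimethoxyphenyl)-2-{2-(TBS-oxy)-5-[3-(TBS-oxy)propyl]-3-methoxyphenyl}-3-hydroxy-1-[(S)-4-benzyl-2-thioxothiazolidin-3-yl]propan-1-one | O[C@H](c1cc(OC)c(OCc2ccccc2)c(OC)c1)[C@H](c1cc(CCCO[Si](C)(C)C(C)(C)C)cc(OC)c1O[Si](C)(C)C(C)(C)C)C(=O)N1[C@@H](Cc2ccccc2)CSC1=S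
F3 | step 10 | (S)-4-benzyl-3-[(2S,3S)-3-(4-benzyloxy-3,5-dimethoxyphenyl)-2-{2-(TBS-oxy)-5-[3-(TBS-oxy)propyl]-3-methoxyphenyl}-3-(triethylsilyloxy)propanoyl]oxazolidin-2-one | CC[Si](CC)(CC)O[C@H](c1cc(OC)c(OCc2ccccc2)c(OC)c1)[C@H](c1cc(CCCO[Si](C)(C)C(C)(C)C)cc(OC)c1O[Si](C)(C)C(C)(C)C)C(=O)N1[C@@H](Cc2ccccc2)COC1=O
F4 | step 10 | (2R,3S)-3-(4-benzyloxy-3,5-dimethoxyphenyl)-2-{2-(TBS-oxy)-5-[3-(TBS-oxy)propyl]-3-methoxyphenyl}-3-(triethylsilyloxy)propan-1-ol | CC[Si](CC)(CC)O[C@H](c1cc(OC)c(OCc2ccccc2)c(OC)c1)[C@H](c1cc(CCCO[Si](C)(C)C(C)(C)C)cc(OC)c1O[Si](C)(C)C(C)(C)C)CO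
F5 | step 12 | (1S,2R)-1-(4-hydroxy-3,5-dimethoxyphenyl)-2-[2-hydroxy-5-(3-hydroxypropyl)-3-methoxyphenyl]propane-1,3-diol | O[C@H](c1cc(OC)c(O)c(OC)c1)[C@H](c1cc(CCCO)cc(OC)c1O)CO
F6 | step 12 | 4-[(2R)-3-hydroxy-2-(2-hydroxy-5-(3-hydroxypropyl)-3-methoxyphenyl)propylidene]-2,6-dimethoxycyclohexa-2,5-dien-1-one | O=C1C(OC)=CC(=C[C@H](c2cc(CCCO)cc(OC)c2O)CO)C=C1OC
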